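The readings were generated by integration with constants of no real substance; noise was put on by code.

Teal's last reading still has isomer of the product at 20.6% against target at 5.7%, yet the isomer's rise is flattening, so what matters is how much isomer the leftovers can hold.

| setting | teal | oak | ash | larch | maple |
|---|---|---|---|---|---|
| starting material | 2.2 M | 1.5 M | 1.5 M | 1.5 M | 1.5 M |
| partner | 1.1 equiv | 1.10 equiv | 1.10 equiv | 1.10 equiv | 1.10 equiv |
| temperature | 50 °C | 50 °C | 25 °C | 75 °C | 0 °C |
| remark | run made earlier |  |  |  |  |
| time |  | 12 h | 12 h | 12 h | 12 h |

teal run (percent of the starting material charged)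

| time / min | target / % | isomer of the product / % |
|---|---|---|
| 12.0 | 0.4 | 5.0 |
| 25.0 | 0.5 | 9.2 |
| 40.0 | 1.4 | 13.7 |
| 50.0 | 2.9 | 15.5 |
| 60.0 | 3.9 | 17.8 |
| 80.0 | 5.7 | 20.6 |

(scatter of a reading: 0.3 percentage points)

- target is meant together with its crystals
- solid, in amounts per volume of the solution: crystals
- steps under discussion: starting material <-> tautomer; starting material + partner <-> isomer of the product; partner + tautomer -> target; crystals <-> target
- the earlier runs do not show what temperature does; that part of a forecast is a guess

* the best flask by share of target in all that became target or isomer of the product; "all alike" if 1.5 percentage points covers them all (oak / ash / larch / maple / all alike)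
* share of target in all that became target or isomer of the product, oak
* share of target in all that became target or isomer of the product, ash
* share of target in all that became target or isomer of the product, larch
* share of target in all that became target or isomer of the product, maple

My reckoning runs on teal, the one run with readings.

1. Partner leaves by two steps, so what it has lost stands in target or isomer: 26.3% of the starting charge at the last reading. That leaves 1.84 M of partner and 1.62 M of starting material, tautomer still counted with it.

2. The isomer rises by 0.00417 min⁻¹ of the charge at first and by 0.00140 min⁻¹ at the end. The first slope gives a forward constant of 0.00172 L mol⁻¹ min⁻¹.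

3. Read as a decay, the two slopes give 0.0170 min⁻¹, a half-life of 40.7 min, short beside 12 h. So at 50 °C the isomer has time to keep up with its leftovers. The plateau lies near 28.8%, which gives a first quotient of 0.265 L mol⁻¹.

4. That plateau is the weak link: it is extrapolated. Instead, I take the last interval as forward minus back. Forward is 0.00234 min⁻¹, so the back constant is 0.00455 min⁻¹. This gives the isomer quotient, isomer over starting material times partner at balance, 0.379 L mol⁻¹, a reading with the scatter of teal in it.

At a fixed temperature, once a flask's isomer has reached balance, it stands at this quotient times the product of its leftovers. Temperature stays a guess.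

The forecast says larch, with oak 58%, ash 20%, larch 88% and maple 6%, on the ground that “the isomer drains into it through the starting material”.

The simulation gives larch: oak 60.1%, ash 13.1%, larch 98.7%, maple 0.489%. Larch stands above the forecast and maple below it.

    starting material ⇌ tautomer (K = 0.620, k = 1.30 × 10⁻⁴ s⁻¹, Ea = 91.0 kJ mol⁻¹, ΔH = −23.0 kJ mol⁻¹)
    starting material + partner ⇌ isomer of the product (K = 0.700 L mol⁻¹, k = 3.40 × 10⁻⁵ L mol⁻¹ s⁻¹, Ea = 87.0 kJ mol⁻¹, ΔH = −23.0 kJ mol⁻¹)
    partner + tautomer → target (k = 3.60 × 10⁻⁵ L mol⁻¹ s⁻¹, Ea = 90.0 kJ mol⁻¹)
    crystals ⇌ target, rate k4*(cs4 - [target]) while solid is left; crystals form when [target] > cs4 (solubility = 0.660 M, k = 0.00180 s⁻¹)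
    (constants at 50 °C)

In larch the isomer step relaxes with a half-life of 0.178 h, short against 12 h. The quotient, carried over from 50 °C as a guess, gives 1.11% of isomer from the leftovers at 12.0 h, and the flask holds 1.16%. Now take a second flask, like larch but with 0.280 equiv of partner, the limiting reagent, down to 1.91% of its charge. The quotient gives 0.165% of isomer and a share of 99.4%. The simulation gives 0.181% and 99.3%.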